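## Analysis of the target

The target, 3,5,6-tribromo-2-(2,3,5-tribromo-4-hydroxyphenoxy)benzene-1,4-diol (C12H4Br6O4), is two benzene rings joined through one ether oxygen, with no further ring and no chain. Ring A is numbered from its phenol carbon (C1 OH, C2 Br, C3 the only ring hydrogen, C4 the ether oxygen, C5 and C6 Br), and ring B from its ether carbon C1' (OH at C2' and C5', Br at C3', C4' and C6'), which makes ring B a fully substituted hydroquinone. There is no stereocenter, and rotation about the diaryl ether bonds is not expected to be frozen, so no stereochemical question arises. The sensitive points are the hydroquinone of ring B (air oxidation to the quinone), the 4-aryloxyphenol of ring A (strong oxidants give a quinone with loss of ring B) and six aryl bromides, which rule out organolithium reagents, hydrogenation and low-valent palladium or copper once they are in place. The first difficulty is that the ether oxygen of ring B sits between two ortho substituents on an electron-poor ring and is a poor partner for Ullmann or SNAr ether formation. The second is that ring A needs bromine at C5 but hydrogen at C3, although both carbons are meta to the hydroxyl and ortho to the ether oxygen. The strategy rests on ring A being a hydroquinone monoaryl ether, with the C1 hydroxyl para to the C4 ether oxygen, which is the pattern that benzannulation of an alkenyl(oxy)carbene complex of chromium produces: C4 and its oxygen from the carbene carbon, C1 and its hydroxyl from a carbonyl ligand, C5 and C6 from the alkenyl group, C2 and C3 from an alkyne.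

## Retrosynthetic reasoning

14 to 13. The O–CH3 bonds at C2' and C5' of 13 are cut first. The hydroquinone is carried as its dimethyl ether throughout, because the free form would be oxidised by the brominating agent of the preceding step and would interfere with the organometallic chemistry before that. Methyl is chosen because it tolerates chromium carbonyl chemistry, heat and electrophilic bromination. Forward, two methyl ethers, each flanked by two ortho substituents, must be cleaved by a Lewis acid without touching the diaryl ether or any C–Br bond.

13 to 12. The three C–Br bonds of ring A are cut next. C2–Br and C5–Br are traced to C–Si bonds, and C6–Br to a C–H bond ortho to the free hydroxyl. This is where the problem of ring A is solved: C3 and C5 are electronically alike, and only a group already sitting on C5 and replaced at its own carbon can tell them apart. Forward, three electrophilic substitutions are needed, two ipso at silicon and one at C6–H, and none at C3–H.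

12 to 9 and 10. Ring A is taken apart at C3–C4, C1–C2 and C1–C6. C4 with its aryloxy group becomes the carbene carbon of 9, C5 (with silicon) and C6 its vinyl group, C2 (with silicon) and C3 (with hydrogen) the two carbons of 10, and C1 with its oxygen a carbonyl ligand of 9. Cutting here and not at the ether oxygen means the aryl–O bond of ring A is never made on an aromatic carbon; the ring is grown around a carbon that already bears the oxygen of ring B. Forward, the carbene complex must take up 10 in one orientation, insert a carbonyl ligand and close a six-membered ring, the arene appearing first as its chromium complex 11.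

9 to 7 and 2. The bond between the carbene carbon and the ring B oxygen is cut. O-Acylation of 7 gives 8, whose carbene carbon is as electrophilic as the carbonyl carbon of a mixed anhydride, and the phenolic oxygen of 2 displaces the acyloxy group there. Ring B arrives with all three bromines, so ring B never has to be brominated in the presence of ring A.

7 to 3 and 4. The C4–C5 bond is cut. Halogen–metal exchange on 3 gives 5, which adds to a carbonyl ligand of 4 to give 6, and cation exchange gives the storable salt 7. The silicon on the metallated carbon of 3 is the silicon that later marks C5.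

2 to 1. The three C–Br bonds of ring B are cut. Since 1 has exactly three free ring carbons and all are brominated, the forward reaction has no regiochemical choice to make.

## Alternatives that were turned down

Alternative 1: All six C–Br bonds are disconnected at once, back to the bromine-free triol ether 2-(4-hydroxyphenoxy)benzene-1,4-diol A1.
- Forward key step: about seven equivalents of Br2 in dry acetic acid would oxidise ring B of A1 to its quinone and form the C–Br bonds at C3', C4', C6', C2, C6 and C5, giving 3,5,6-tribromo-2-(2,3,5-tribromo-4-hydroxyphenoxy)-1,4-benzoquinone A2. A mild reduction of A2 would then give the target.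
- For: it is the shortest route, needs no protecting groups or metals, and the ether of A1 is formed on unhindered, bromine-free rings. C2 and C6 are ortho to the hydroxyl, and C3 and C5 are equivalent until one is brominated, so ring A has no positional problem.
- Against: ring A has a counting problem instead. It must stop at three bromines while the electron-poor quinone ring B, which brominates only by addition and re-oxidation, must be driven to three. Conditions strong enough for ring B should take ring A to the tetrabromide, and milder ones should leave ring B short. The aryloxyquinone A2 is also a vinylogous ester, so bromide or HBr can displace the aryloxy group by addition–elimination and break the ether.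
- Comparison: Alternative 1 is clearly stronger in step economy. The chosen strategy offers in its place a separate structural cause for every bromine (exhaustive substitution of 1, silicon at C2 and C5, the hydroxyl for C6), so the outcome does not depend on matching the rates of six brominations in two different rings.

Alternative 2: Ring A is traced to a cyclohexanone, so the ether O–C4 bond is made at an sp3 carbon, by O-alkylation of 2 at a secondary carbon of a saturated six-membered ring, leading to the ketone 4-(3,4,6-tribromo-2,5-dimethoxyphenoxy)cyclohexanone A3.
- Forward key step: the ketone A3 would be brominated four times alpha to the carbonyl with Br2 in acetic acid, then lose two HBr on warming with Li2CO3 and LiBr in DMF. This makes the C2–Br and C6–Br bonds and aromatises the ring to 2,6-dibromo-4-(3,4,6-tribromo-2,5-dimethoxyphenoxy)phenol A4.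
- For: the acidic phenol 2 is a good oxygen pronucleophile for Mitsunobu or sulfonate displacement, the hindered aryl–O coupling is avoided, and every reaction type on the way to A3 and A4 is known. On precedent this alternative is stronger than the chosen route.
- Against: the phenol A4 still lacks the C5 bromine. C3 and C5 are equivalent in A4, so a further bromination is unambiguous in position, but it must occur meta to the hydroxyl on a ring already holding two bromines and must stop after one. Displacement at a secondary cyclohexyl carbon by a hindered, weakly nucleophilic phenoxide competes with elimination. The step count (ether formation, ketone release, bromination with aromatisation, the extra bromination, demethylation, plus the preparation of 2) is no shorter than the chosen route.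
- Comparison: the chosen strategy offers a C5 bromine fixed by a C–Si bond in place of a forcing monobromination, and an ether formed at an sp2 carbene carbon that has no elimination pathway.

Alternative 3: The O–C4 and C5–Br bonds of ring A are disconnected together across an aryne.
- Forward key step: CsF would convert 3,5-dibromo-4-methoxy-2-(trimethylsilyl)phenyl trifluoromethanesulfonate A5 into its aryne. The phenoxide of 2 would add at the aryne carbon that becomes C4, and the resulting C5 anion would take bromine from CBr4, giving 2,3,5-tribromo-4-methoxyphenyl 3,4,6-tribromo-2,5-dimethoxyphenyl ether A6.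
- For: it is convergent, makes two adjacent bonds in one operation, and the bromine next to the aryne of A5 directs the nucleophile to the distal carbon, so the regiochemistry has a sound basis. It is as strong as the chosen route in regiochemical logic and arguably stronger in that the C5 bromine is installed directly.
- Against: the C5 anion sits ortho to the C6 bromine and can expel bromide to form a second aryne. Protonation of the anion competes with bromine transfer and would leave C5–H. The hindered, weakly nucleophilic phenoxide must intercept a short-lived aryne while CBr4 and fluoride are present. The pentasubstituted precursor A5 needs its own multi-step synthesis, and the triether A6 needs three ether cleavages.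
- Comparison: both routes depend on an untested key step. The chosen strategy reaches its key precursor in three steps from purchasable materials and has no carbanion next to a leaving group.

Key step: step 4

Assumption: 2,5-dimethoxyphenol (1) and (1-bromovinyl)trimethylsilane (3) are taken as purchasable, and the ring A locants defined above are kept in all names, even where lowest-locant rules would renumber.

## Route

Step 1
Reactants: 1 2,5-dimethoxyphenol
Product: 2 3,4,6-tribromo-2,5-dimethoxyphenol
Conditions: Br2 (3.3 equiv), AcOH, 20 → 50 °C
Reagents that add atoms: bromine, BrBr
Why: Electrophilic aromatic bromination; the hydroxyl and both methoxy groups activate all three free ring carbons (C4 para and C6 ortho to OH first, C3 ortho to the C2 methoxy last on warming), and since every free position is brominated no regiochemical choice arises.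

Step 2
Reactants: 3 (1-bromovinyl)trimethylsilane; 4 hexacarbonylchromium, Cr(CO)6
Product: 7 tetramethylammonium pentacarbonyl[1-oxido-2-(trimethylsilyl)prop-2-en-1-ylidene]chromate, via 1-lithio-1-(trimethylsilyl)ethene 5 (not isolated), via lithium acylchromate 6 (not isolated)
Conditions: t-BuLi (2.0 equiv), Et2O, −78 °C; Cr(CO)6, Et2O, −78 → 20 °C; Me4NBr, degassed H2O, CH2Cl2 extraction
Reagents that add atoms: tert-butyllithium, CC(C)(C)[Li] (supplies the lithium of intermediates 5 and 6 only); tetramethylammonium bromide, C[N+](C)(C)C.[Br-]
Why: Lithium–bromine exchange gives the α-silyl vinyllithium without moving the metal, and its addition to a carbonyl ligand of Cr(CO)6 is the first stage of the Fischer carbene synthesis; cation exchange gives the tetramethylammonium acylchromate, which can be dried and stored.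

Step 3
Reactants: 7 tetramethylammonium pentacarbonyl[1-oxido-2-(trimethylsilyl)prop-2-en-1-ylidene]chromate; 2 3,4,6-tribromo-2,5-dimethoxyphenol
Product: 9 pentacarbonyl[(3,4,6-tribromo-2,5-dimethoxyphenoxy)(1-trimethylsilylvinyl)carbene]chromium, via acetoxycarbene complex 8 (not isolated)
Conditions: AcBr (1.0 equiv), CH2Cl2, −40 °C; then 2 (1.1 equiv), −40 → −10 °C, Ar; cold filtration through silica
Reagents that add atoms: acetyl bromide, CC(=O)Br (supplies the acetoxy group of intermediate 8 only, which leaves as acetic acid)
Why: O-Acylation of the acylchromate gives an acyloxycarbene complex whose carbene carbon behaves like the carbonyl carbon of a mixed anhydride, and addition–elimination by the phenolic oxygen of 2 displaces acetate (the acyloxy-exchange route to alkoxy- and aryloxycarbene complexes). The hindered oxygen of 2 attacks a planar, strongly electrophilic sp2 carbon and not an arene, so no metal-catalysed C–O coupling is needed.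

Step 4
Reactants: 9 pentacarbonyl[(3,4,6-tribromo-2,5-dimethoxyphenoxy)(1-trimethylsilylvinyl)carbene]chromium; 10 trimethylsilylacetylene
Product: 12 4-(3,4,6-tribromo-2,5-dimethoxyphenoxy)-2,5-bis(trimethylsilyl)phenol, via arene tricarbonylchromium complex 11 (not isolated)
Conditions: Me3SiC≡CH (2 equiv), THF (0.05 M), 50 °C, Ar, sealed vessel; then air, Et2O, 20 °C, filtration through silica
Reagents that add atoms: none
Why: Proposed new method: the closest known reaction type is the Dötz benzannulation of alkenyl(alkoxy)carbene complexes of zerovalent chromium with terminal and silyl alkynes to 4-alkoxyphenols, and what has not been shown is this reaction with a doubly ortho-substituted, electron-poor aryloxy group on the carbene carbon next to an α-silylvinyl group. Thermal loss of one cis carbonyl ligand from 9 (expected to be easier than from an alkoxy analogue because the aryloxy oxygen donates less to the carbene carbon, and possibly helped by transient coordination of the C2' methoxy oxygen) opens a site for the alkyne, which inserts into the Cr=C bond to give an η3-vinylcarbene in which the former carbene carbon C4 is bonded to the alkyne CH (C3–C4 bond). Carbonyl insertion at the new, silyl-bearing carbene carbon then gives an η4-dienylketene (C1–C2 bond). Ring A closes by thermal 6π electrocyclization of this dienylketene, the ketene carbon C1 bonding to the vinyl CH2 carbon C6, and a hydrogen shift from C6 to oxygen aromatises the cyclohexadienone to the phenol, which is formed as its Cr(CO)3 complex 11 and freed by air. No stereocenter is formed. Two selectivities are needed: alkyne insertion with SiMe3 at C2 beside the CO-derived C1 and H at C3 beside C4, which the size difference between H and SiMe3 should secure because the larger alkyne substituent takes the metal-bound carbon of the vinylcarbene; and CO insertion with six-ring closure in preference to five-ring products, which chromium, THF as a coordinating solvent and an alkenyl carbene substituent all favour. The silicon on the vinyl group ends at C5, and the bromines of ring B are spectators because chromium carbonyl fragments are not expected to insert into aryl–Br bonds at this temperature.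

Step 5
Reactants: 12 4-(3,4,6-tribromo-2,5-dimethoxyphenoxy)-2,5-bis(trimethylsilyl)phenol
Product: 13 2,5,6-tribromo-4-(3,4,6-tribromo-2,5-dimethoxyphenoxy)phenol (2,3,6-tribromo by lowest locants)
Conditions: Br2 (3.1 equiv), NaOAc (3.5 equiv), CH2Cl2–AcOH, 0 → 20 °C
Reagents that add atoms: bromine, BrBr
Why: Electrophilic bromination of a phenol combined with ipso-bromodesilylation: the hydroxyl directs bromine to both ortho carbons (C6–H and, ipso, C2–Si), and the C5 silane, ortho to the ether oxygen, is replaced at its own carbon because the β-silyl-stabilised σ-complex forms and collapses faster than attack at C3–H. The acetate buffer removes HBr, which would otherwise protodesilylate C5; ring B has no free position.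

Step 6
Reactants: 13 2,5,6-tribromo-4-(3,4,6-tribromo-2,5-dimethoxyphenoxy)phenol
Product: 14 3,5,6-tribromo-2-(2,3,5-tribromo-4-hydroxyphenoxy)benzene-1,4-diol (target, CNP0277646.0)
Conditions: BBr3 (6 equiv), CH2Cl2, −78 → 20 °C; degassed H2O, work-up under Ar
Reagents that add atoms: none
Why: Lewis-acid cleavage of aryl methyl ethers: BBr3 binds the two methoxy oxygens, which are twisted out of the ring plane by their ortho neighbours and therefore basic, and bromide attacks the methyl carbons. The diaryl ether has no sp3 carbon to attack and the C–Br bonds are inert; oxygen is excluded in the work-up because the product is a hydroquinone.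

## Compound list

1 | 2,5-dimethoxyphenol | COc1ccc(OC)c(O)c1 | starting material
2 | 3,4,6-tribromo-2,5-dimethoxyphenol | Oc1c(OC)c(Br)c(Br)c(OC)c1Br | intermediate
3 | (1-bromovinyl)trimethylsilane | C=C(Br)[Si](C)(C)C | starting material
4 | hexacarbonylchromium, Cr(CO)6 | O=C=[Cr](=C=O)(=C=O)(=C=O)(=C=O)=C=O | starting material
5 | 1-lithio-1-(trimethylsilyl)ethene | [Li]C(=C)[Si](C)(C)C | intermediate
6 | lithium pentacarbonyl[1-oxido-2-(trimethylsilyl)prop-2-en-1-ylidene]chromate | [Li+].[O-]C(C(=C)[Si](C)(C)C)=[Cr](=C=O)(=C=O)(=C=O)(=C=O)=C=O | intermediate
7 | tetramethylammonium pentacarbonyl[1-oxido-2-(trimethylsilyl)prop-2-en-1-ylidene]chromate | C[N+](C)(C)C.[O-]C(C(=C)[Si](C)(C)C)=[Cr](=C=O)(=C=O)(=C=O)(=C=O)=C=O | intermediate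
8 | pentacarbonyl[acetoxy(1-trimethylsilylvinyl)carbene]chromium | CC(=O)OC(C(=C)[Si](C)(C)C)=[Cr](=C=O)(=C=O)(=C=O)(=C=O)=C=O | intermediate
9 | pentacarbonyl[(3,4,6-tribromo-2,5-dimethoxyphenoxy)(1-trimethylsilylvinyl)carbene]chromium | C=C([Si](C)(C)C)C(Oc1c(OC)c(Br)c(Br)c(OC)c1Br)=[Cr](=C=O)(=C=O)(=C=O)(=C=O)=C=O | intermediate
10 | trimethylsilylacetylene | C#C[Si](C)(C)C | starting material
11 | tricarbonyl[η6-4-(3,4,6-tribromo-2,5-dimethoxyphenoxy)-2,5-bis(trimethylsilyl)phenol]chromium, ring A bound to chromium (metal fragment written separately) | Oc1c([Si](C)(C)C)cc(Oc2c(OC)c(Br)c(Br)c(OC)c2Br)c([Si](C)(C)C)c1.[Cr](=C=O)(=C=O)=C=O | intermediate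
12 | 4-(3,4,6-tribromo-2,5-dimethoxyphenoxy)-2,5-bis(trimethylsilyl)phenol | Oc1c([Si](C)(C)C)cc(Oc2c(OC)c(Br)c(Br)c(OC)c2Br)c([Si](C)(C)C)c1 | intermediate
13 | 2,5,6-tribromo-4-(3,4,6-tribromo-2,5-dimethoxyphenoxy)phenol | Oc1c(Br)cc(Oc2c(OC)c(Br)c(Br)c(OC)c2Br)c(Br)c1Br | intermediate
14 | 3,5,6-tribromo-2-(2,3,5-tribromo-4-hydroxyphenoxy)benzene-1,4-diol | Oc1c(Br)cc(Oc2c(O)c(Br)c(Br)c(O)c2Br)c(Br)c1Br | target

## Step count and least certain steps

Total: 6 steps. Longest linear sequence: 5 steps (1 → 2 → 9 → 12 → 13 → 14, or equally 3 → 7 → 9 → 12 → 13 → 14).

Step 4 (key step, the one step beyond known reaction classes).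
- What may go wrong: the sequence may stop at the silyl-stabilised dienylketene, which cannot cyclise if its central double bond has the wrong geometry. The aryloxycarbene, more electrophilic and less stable than an alkoxy analogue, may decompose or hydrolyse before it takes up the alkyne. The unsubstituted vinyl terminus may undergo conjugate addition or oligomerisation. Migration of the C2 silyl group to the phenolic oxygen may also occur, but it would be tolerable, since C2 is ortho to the hydroxyl and is brominated in step 5 with or without silicon.
- Fallback (known chemistry, from 2 to 13): the phenoxide of 2 (K2CO3, DMF, 120 °C) would displace fluoride from 4-fluorobenzaldehyde by SNAr to give 4-(3,4,6-tribromo-2,5-dimethoxyphenoxy)benzaldehyde F1. Baeyer–Villiger oxidation with mCPBA in CH2Cl2, with migration of the aryl group that carries the para aryloxy donor, would give 4-(3,4,6-tribromo-2,5-dimethoxyphenoxy)phenyl formate F2, and K2CO3 in MeOH would release 4-(3,4,6-tribromo-2,5-dimethoxyphenoxy)phenol F3. Br2 (3 equiv, AcOH, 20 → 60 °C) would then brominate both carbons ortho to the hydroxyl and one of the two remaining ring A carbons. Those two are equivalent at that stage, so either attack leads to 13, provided the reaction is stopped before the last hydrogen is replaced.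

Step 3.
- What may go wrong: the weakly nucleophilic, doubly ortho-flanked phenol may attack the carbene carbon too slowly, so that 8 decomposes as the mixture warms, or acyl transfer to the phenol oxygen may compete and return the acylchromate.
- Fallback (from 7 and 1 to 13): the bromine-free phenol 1 is carried through the carbene chemistry and ring B is brominated late. Complex 8, generated from 7 as in step 3, would be exchanged with 1 to give pentacarbonyl[(2,5-dimethoxyphenoxy)(1-trimethylsilylvinyl)carbene]chromium F4. Benzannulation with 10 under the conditions of step 4 would give tricarbonyl[η6-4-(2,5-dimethoxyphenoxy)-2,5-bis(trimethylsilyl)phenol]chromium F5, and air would free 4-(2,5-dimethoxyphenoxy)-2,5-bis(trimethylsilyl)phenol F6. Br2 (6 equiv, NaOAc, CH2Cl2–AcOH) would then brominate ring B at all three of its free carbons and ring A as in step 5, rejoining the route at 13. This relies on ring B, with three oxygen donors, taking its third bromine before the lone C3–H of the tribrominated ring A reacts.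

Step 5.
- What may go wrong: protodesilylation at C5 by HBr may compete with ipso-bromination, a fourth bromine may enter at C3, or the 4-aryloxyphenol may be oxidised with loss of ring B when excess bromine meets the free phenol.
- Fallback (from 12 to 13): the ipso substitutions are separated from the hydroxyl-directed one. Ac2O and pyridine would give 4-(3,4,6-tribromo-2,5-dimethoxyphenoxy)-2,5-bis(trimethylsilyl)phenyl acetate F7. On this deactivated, oxidation-resistant ring, Br2 (2.2 equiv, CH2Cl2, 0 → 20 °C) would replace only the two silyl groups to give 2,5-dibromo-4-(3,4,6-tribromo-2,5-dimethoxyphenoxy)phenyl acetate F8. K2CO3 in MeOH would release 2,5-dibromo-4-(3,4,6-tribromo-2,5-dimethoxyphenoxy)phenol F9, and NBS (1.0 equiv, MeCN, 0 °C) would brominate C6, the only free carbon ortho to the hydroxyl, to give 13.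

## Further compounds

F1 | step 4 | 4-(3,4,6-tribromo-2,5-dimethoxyphenoxy)benzaldehyde | O=Cc1ccc(Oc2c(OC)c(Br)c(Br)c(OC)c2Br)cc1
F2 | step 4 | 4-(3,4,6-tribromo-2,5-dimethoxyphenoxy)phenyl formate | O=COc1ccc(Oc2c(OC)c(Br)c(Br)c(OC)c2Br)cc1
F3 | step 4 | 4-(3,4,6-tribromo-2,5-dimethoxyphenoxy)phenol | Oc1ccc(Oc2c(OC)c(Br)c(Br)c(OC)c2Br)cc1
F4 | step 3 | pentacarbonyl[(2,5-dimethoxyphenoxy)(1-trimethylsilylvinyl)carbene]chromium | C=C([Si](C)(C)C)C(Oc1cc(OC)ccc1OC)=[Cr](=C=O)(=C=O)(=C=O)(=C=O)=C=O
F5 | step 3 | tricarbonyl[η6-4-(2,5-dimethoxyphenoxy)-2,5-bis(trimethylsilyl)phenol]chromium, silylated ring bound to chromium (metal fragment written separately) | Oc1c([Si](C)(C)C)cc(Oc2cc(OC)ccc2OC)c([Si](C)(C)C)c1.[Cr](=C=O)(=C=O)=C=O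
F6 | step 3 | 4-(2,5-dimethoxyphenoxy)-2,5-bis(trimethylsilyl)phenol | Oc1c([Si](C)(C)C)cc(Oc2cc(OC)ccc2OC)c([Si](C)(C)C)c1
F7 | step 5 | 4-(3,4,6-tribromo-2,5-dimethoxyphenoxy)-2,5-bis(trimethylsilyl)phenyl acetate | CC(=O)Oc1c([Si](C)(C)C)cc(Oc2c(OC)c(Br)c(Br)c(OC)c2Br)c([Si](C)(C)C)c1
F8 | step 5 | 2,5-dibromo-4-(3,4,6-tribromo-2,5-dimethoxyphenoxy)phenyl acetate | CC(=O)Oc1c(Br)cc(Oc2c(OC)c(Br)c(Br)c(OC)c2Br)c(Br)c1
F9 | step 5 | 2,5-dibromo-4-(3,4,6-tribromo-2,5-dimethoxyphenoxy)phenol | Oc1c(Br)cc(Oc2c(OC)c(Br)c(Br)c(OC)c2Br)c(Br)c1
A1 | alternative 1 | 2-(4-hydroxyphenoxy)benzene-1,4-diol | Oc1ccc(Oc2cc(O)ccc2O)cc1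
A2 | alternative 1 | 3,5,6-tribromo-2-(2,3,5-tribromo-4-hydroxyphenoxy)-1,4-benzoquinone | O=C1C(Br)=C(Br)C(=O)C(Oc2cc(Br)c(O)c(Br)c2Br)=C1Br
A3 | alternative 2 | 4-(3,4,6-tribromo-2,5-dimethoxyphenoxy)cyclohexanone | O=C1CCC(Oc2c(OC)c(Br)c(Br)c(OC)c2Br)CC1
A4 | alternative 2 | 2,6-dibromo-4-(3,4,6-tribromo-2,5-dimethoxyphenoxy)phenol | Oc1c(Br)cc(Oc2c(OC)c(Br)c(Br)c(OC)c2Br)cc1Br
A5 | alternative 3 | 3,5-dibromo-4-methoxy-2-(trimethylsilyl)phenyl trifluoromethanesulfonate | COc1c(Br)cc(OS(=O)(=O)C(F)(F)F)c([Si](C)(C)C)c1Br
A6 | alternative 3 | 2,3,5-tribromo-4-methoxyphenyl 3,4,6-tribromo-2,5-dimethoxyphenyl ether | COc1c(Br)cc(Oc2c(OC)c(Br)c(Br)c(OC)c2Br)c(Br)c1Br
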